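**Retrosynthetic overview**

1. The only ring, the 5,5-dimethylfuran-2(5H)-ylidene (O1, C2, C3, C4, C5), is made last and in one flask. C3–C4 comes from an aldol addition of the open-chain vinylogous amide 20 to aldehyde 23, and O1–C2 from an acid-triggered ring closure; the same acid releases the formyl, 2-oxoethyl and methyl ketone groups.
2. Enabling feature: C5 is quaternary (CMe2, no hydrogen), so the ring-closed hemiketal cannot aromatise to a furan. It must dehydrate out of the ring to the push–pull vinylogous formate O1–C2=C–CH=O, a thermodynamic sink whose exocyclic double bond can equilibrate to E.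
3. 20 comes from aldehyde 16 by Stork acylation, and 16 from the propenyl acid 12 by cross-metathesis and oxidation. 12 comes from ester 9 by Ireland–Claisen rearrangement, which sets both stereocenters from (S)-but-3-en-2-ol.
4. 9 is the ester of acid 5 (organocopper addition to an allenoate) with alcohol 8 (cross-metathesis).
5. Ring order: no ring of the target is carried through the route; the dihydrofuran is formed only in step 12.

Key step: step 12

Remark: the target is taken as the open-chain form drawn; lactol forms that the 1,5-dialdehyde or the 5-oxo acid may reach reversibly are regarded as the same compound.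

**Step 1**
Reactants: 1 2-(3-chloropropyl)-2-methyl-1,3-dioxolane; 2 ethyl buta-2,3-dienoate
Product: 4 ethyl 3-methylidene-6-(2-methyl-1,3-dioxolan-2-yl)hexanoate, via alkylmagnesium chloride 3 (not isolated)
Conditions: Mg, THF, 50 °C; CuBr·SMe2 (10 mol %), THF, −78 °C, then 2; NH4Cl (aq), −78 °C
Reagents that add atoms: none
Why: Organocopper conjugate addition to an allenoate: the alkyl group from 3 adds to the central allene carbon and kinetic α-protonation of the dienolate at −78 °C leaves the 1,1-disubstituted β,γ-alkene; no stereocenter is formed.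

**Step 2**
Reactants: 4 ethyl 3-methylidene-6-(2-methyl-1,3-dioxolan-2-yl)hexanoate
Product: 5 3-methylidene-6-(2-methyl-1,3-dioxolan-2-yl)hexanoic acid
Conditions: LiOH·H2O, THF/H2O, 0 °C → rt; 1 M HCl to pH 4, 0 °C
Reagents that add atoms: lithium hydroxide, [Li+].[OH-]
Why: Saponification at low temperature; the carboxylate that forms is not enolised further, so the β,γ-alkene should stay out of conjugation, and the brief cold acidification spares the dioxolane.

**Step 3**
Reactants: 6 (S)-but-3-en-2-ol; 7 4,4-diethoxybut-1-ene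
Product: 8 (2S,3E)-6,6-diethoxyhex-3-en-2-ol
Conditions: second-generation Hoveyda–Grubbs catalyst (3 mol %), 7 (3 equiv), CH2Cl2, 40 °C
Reagents that add atoms: none
Why: Olefin cross-metathesis of two terminal alkenes with loss of ethylene should give the (E)-alkene under thermodynamic control; the carbinol stereocenter of 6 is not involved and stays S.

**Step 4**
Reactants: 5 3-methylidene-6-(2-methyl-1,3-dioxolan-2-yl)hexanoic acid; 8 (2S,3E)-6,6-diethoxyhex-3-en-2-ol
Product: 9 (2S,3E)-6,6-diethoxyhex-3-en-2-yl 3-methylidene-6-(2-methyl-1,3-dioxolan-2-yl)hexanoate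
Conditions: EDC·HCl, DMAP (10 mol %), CH2Cl2, 0 °C
Reagents that add atoms: none
Why: Steglich esterification under mild carbodiimide activation at 0 °C joins the fragments without touching the carbinol stereocenter and with little time for base-mediated migration of the β,γ-alkene.

**Step 5**
Reactants: 9 (2S,3E)-6,6-diethoxyhex-3-en-2-yl 3-methylidene-6-(2-methyl-1,3-dioxolan-2-yl)hexanoate
Product: 12 (2R,3R,4E)-3-(2,2-diethoxyethyl)-2-[5-(2-methyl-1,3-dioxolan-2-yl)pent-1-en-2-yl]hex-4-enoic acid, via silyl ketene acetal 10 (not isolated), via trimethylsilyl ester 11 (not isolated)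
Conditions: LiN(i-Pr)2, THF/DMPU (4:1), −78 °C; Me3SiCl, Et3N, −78 → 45 °C; NaH2PO4 (aq)
Reagents that add atoms: none
Why: Ireland–Claisen rearrangement: deprotonation in THF/DMPU should give the Z(O)-enolate and hence the (Z)-silyl ketene acetal 10, whose [3,3] shift through a chair transition state with the (E)-alkene and the carbinol methyl group pseudo-equatorial relays the (S)-carbinol centre to C3 and fixes C2 relative to it, giving the (2R,3R) acid with an (E)-propenyl group.

**Step 6**
Reactants: 12 (2R,3R,4E)-3-(2,2-diethoxyethyl)-2-[5-(2-methyl-1,3-dioxolan-2-yl)pent-1-en-2-yl]hex-4-enoic acid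
Product: 13 2-(trimethylsilyl)ethyl (2R,3R,4E)-3-(2,2-diethoxyethyl)-2-[5-(2-methyl-1,3-dioxolan-2-yl)pent-1-en-2-yl]hex-4-enoate
Conditions: Me3SiCH2CH2OH, PPh3, DIAD, THF, 0 °C → rt
Reagents that add atoms: 2-(trimethylsilyl)ethanol, OCC[Si](C)(C)C
Why: Mitsunobu esterification activates the alcohol and not the acid, so C2 never passes through an acyl-activated, enolisable species; the ester masks the acid for steps 7 and 8 and is later removed by fluoride.

**Step 7**
Reactants: 13 2-(trimethylsilyl)ethyl (2R,3R,4E)-3-(2,2-diethoxyethyl)-2-[5-(2-methyl-1,3-dioxolan-2-yl)pent-1-en-2-yl]hex-4-enoate; 14 vinylboronic acid pinacol ester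
Product: 16 2-(trimethylsilyl)ethyl (2R,3S)-3-(2,2-diethoxyethyl)-2-[5-(2-methyl-1,3-dioxolan-2-yl)pent-1-en-2-yl]-5-oxopentanoate, via alkenylboronate 15 (not isolated)
Conditions: 14 (3 equiv), second-generation Hoveyda–Grubbs catalyst (5 mol %), CH2Cl2, 40 °C; then H2O2 (30 %), NaHCO3 (aq), THF, 0 °C → rt
Reagents that add atoms: hydrogen peroxide, OO
Why: Olefin cross-metathesis replaces the methyl-bearing alkene terminus by a boryl-bearing one (the 1,1-disubstituted alkene should not take part), and oxidation of the alkenylboronate gives the enol and so the aldehyde; C3 keeps its spatial arrangement and only its descriptor changes.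

**Step 8**
Reactants: 16 2-(trimethylsilyl)ethyl (2R,3S)-3-(2,2-diethoxyethyl)-2-[5-(2-methyl-1,3-dioxolan-2-yl)pent-1-en-2-yl]-5-oxopentanoate; 17 acetyl chloride
Product: 19 2-(trimethylsilyl)ethyl (2R,3S,4E)-4-acetyl-3-(2,2-diethoxyethyl)-2-[5-(2-methyl-1,3-dioxolan-2-yl)pent-1-en-2-yl]-5-(morpholin-4-yl)pent-4-enoate, via enamine 18 (not isolated)
Conditions: morpholine, 4 Å MS, CH2Cl2, 0 °C → rt; then Et3N, 17, 0 °C
Reagents that add atoms: morpholine, C1COCCN1
Why: Stork enamine acylation: the aldehyde enamine is acylated on carbon and loses HCl to the base, giving the β-amino enone (vinylogous amide) that carries the 2-acyl aldehyde in masked form; the geometry of its double bond is of no consequence and the stereocenters are untouched.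

**Step 9**
Reactants: 19 2-(trimethylsilyl)ethyl (2R,3S,4E)-4-acetyl-3-(2,2-diethoxyethyl)-2-[5-(2-methyl-1,3-dioxolan-2-yl)pent-1-en-2-yl]-5-(morpholin-4-yl)pent-4-enoate
Product: 20 (2R,3S,4E)-4-acetyl-3-(2,2-diethoxyethyl)-2-[5-(2-methyl-1,3-dioxolan-2-yl)pent-1-en-2-yl]-5-(morpholin-4-yl)pent-4-enoic acid
Conditions: Bu4NF, THF, 0 °C → rt; NaH2PO4 (aq)
Reagents that add atoms: none
Why: Fluoride attacks silicon and the ester fragments to carboxylate, ethylene and Me3SiF, a non-hydrolytic cleavage that spares the vinylogous amide, the acetal and the dioxolane.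

**Step 10**
Reactants: 21 methyl 2-hydroxy-2-methylpropanoate
Product: 22 methyl 2-methyl-2-(triethylsilyloxy)propanoate
Conditions: Et3SiOTf, 2,6-lutidine, CH2Cl2, 0 °C
Reagents that add atoms: triethylsilyl trifluoromethanesulfonate, CC[Si](CC)(CC)OS(=O)(=O)C(F)(F)F
Why: O-Silylation of the hindered tertiary alcohol with a silyl triflate and a non-nucleophilic base; the triethylsilyl ether is stable to hydride and to amide base and falls off in dilute acid.

**Step 11**
Reactants: 22 methyl 2-methyl-2-(triethylsilyloxy)propanoate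
Product: 23 2-methyl-2-(triethylsilyloxy)propanal
Conditions: i-Bu2AlH (1.1 equiv), CH2Cl2, −78 °C; KNaC4H4O6 (aq)
Reagents that add atoms: none
Why: Half-reduction of an α-silyloxy ester with one equivalent of i-Bu2AlH at −78 °C should stop at the aldehyde because the tetrahedral aluminium hemiacetal is stable at that temperature.

**Step 12**
Reactants: 20 (2R,3S,4E)-4-acetyl-3-(2,2-diethoxyethyl)-2-[5-(2-methyl-1,3-dioxolan-2-yl)pent-1-en-2-yl]-5-(morpholin-4-yl)pent-4-enoic acid; 23 2-methyl-2-(triethylsilyloxy)propanal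
Product: 26 (2R,3S)-3-[(1E)-1-(5,5-dimethylfuran-2(5H)-ylidene)-2-oxoethyl]-5-oxo-2-(6-oxohept-1-en-2-yl)pentanoic acid, via acetylated aldol adduct 24 (not isolated), via acetoxy oxolanylidene aldehyde 25 (not isolated)
Conditions: LiN(i-Pr)2 (2.1 equiv), THF, −78 °C; 23, −78 °C; Ac2O (1.2 equiv), −78 → −20 °C; then 2 M HCl (aq)/THF, 0 → 40 °C
Reagents that add atoms: water, O
Why: Proposed new method: the carboxylate/α′-enolate dianion of vinylogous amide 20 (α′-deprotonation of β-amino enones by amide bases is known) adds to aldehyde 23 to form the C3–C4 bond of the future ring, and the aldolate is capped in the flask as acetate 24 so that this oxygen cannot close the competing six-membered dihydropyranone; aqueous acid then removes the silyl group, the freed tertiary hydroxyl adds to the protonated enaminone (a vinylogous iminium ion) at the former ketone carbon in a 5-exo-trig closure that forms the O1–C2 bond, water is lost, the iminium ion is hydrolysed to the aldehyde (a net 1,3-carbonyl transposition, 25), and acetic acid is eliminated from C4 through the dienol to give the C3=C4 bond. The closest known reactions are the cyclodehydration of 1,3-dicarbonyl dianion–epoxide adducts to 2-alkylidenetetrahydrofurans, the acid-mediated cyclisation of γ-hydroxy enones to furans and the Stork–Danheiser transposition of vinylogous esters. No new stereocenter is formed: the acetoxy-bearing carbon is a mixture of epimers and the enaminone may be a mixture of geometrical isomers, and all should converge because that carbon becomes sp2 and the exocyclic C2=C bond of the push–pull product can equilibrate through its O-protonated form to the E isomer, which keeps the branched chain next to O1 and the formyl group next to C3–H. The step needs α′- over α-deprotonation, five- over six-ring closure and dehydration out of the ring; these are secured by carrying the acid as its carboxylate, by the O-acetyl cap, and by the quaternary C5, which bears no hydrogen and so rules out a furan. The same acid cleaves the diethyl acetal and the dioxolane, so that the formyl group, the 2-oxoethyl group and the methyl ketone all appear in this operation.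

**Compound list**

1 | 2-(3-chloropropyl)-2-methyl-1,3-dioxolane | CC1(CCCCl)OCCO1 | starting material
2 | ethyl buta-2,3-dienoate | C=C=CC(=O)OCC | starting material
3 | [3-(2-methyl-1,3-dioxolan-2-yl)propyl]magnesium chloride | CC1(CCC[Mg]Cl)OCCO1 | intermediate
4 | ethyl 3-methylidene-6-(2-methyl-1,3-dioxolan-2-yl)hexanoate | C=C(CCCC1(C)OCCO1)CC(=O)OCC | intermediate
5 | 3-methylidene-6-(2-methyl-1,3-dioxolan-2-yl)hexanoic acid | C=C(CCCC1(C)OCCO1)CC(=O)O | intermediate
6 | (S)-but-3-en-2-ol | C[C@H](O)C=C | starting material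
7 | 4,4-diethoxybut-1-ene | C=CCC(OCC)OCC | starting material
8 | (2S,3E)-6,6-diethoxyhex-3-en-2-ol | C[C@H](O)/C=C/CC(OCC)OCC | intermediate
9 | (2S,3E)-6,6-diethoxyhex-3-en-2-yl 3-methylidene-6-(2-methyl-1,3-dioxolan-2-yl)hexanoate | C=C(CCCC1(C)OCCO1)CC(=O)O[C@@H](C)/C=C/CC(OCC)OCC | intermediate
10 | (Z)-O-trimethylsilyl ketene acetal of 9 | C=C(CCCC1(C)OCCO1)/C=C(\O[Si](C)(C)C)O[C@@H](C)/C=C/CC(OCC)OCC | intermediate
11 | trimethylsilyl (2R,3R,4E)-3-(2,2-diethoxyethyl)-2-[5-(2-methyl-1,3-dioxolan-2-yl)pent-1-en-2-yl]hex-4-enoate | C=C(CCCC1(C)OCCO1)[C@H](C(=O)O[Si](C)(C)C)[C@H](CC(OCC)OCC)/C=C/C | intermediate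
12 | (2R,3R,4E)-3-(2,2-diethoxyethyl)-2-[5-(2-methyl-1,3-dioxolan-2-yl)pent-1-en-2-yl]hex-4-enoic acid | C=C(CCCC1(C)OCCO1)[C@H](C(=O)O)[C@H](CC(OCC)OCC)/C=C/C | intermediate
13 | 2-(trimethylsilyl)ethyl (2R,3R,4E)-3-(2,2-diethoxyethyl)-2-[5-(2-methyl-1,3-dioxolan-2-yl)pent-1-en-2-yl]hex-4-enoate | C=C(CCCC1(C)OCCO1)[C@H](C(=O)OCC[Si](C)(C)C)[C@H](CC(OCC)OCC)/C=C/C | intermediate
14 | vinylboronic acid pinacol ester | C=CB1OC(C)(C)C(C)(C)O1 | starting material
15 | 2-(trimethylsilyl)ethyl (2R,3R,4E)-3-(2,2-diethoxyethyl)-2-[5-(2-methyl-1,3-dioxolan-2-yl)pent-1-en-2-yl]-5-(4,4,5,5-tetramethyl-1,3,2-dioxaborolan-2-yl)pent-4-enoate | C=C(CCCC1(C)OCCO1)[C@H](C(=O)OCC[Si](C)(C)C)[C@H](CC(OCC)OCC)/C=C/B1OC(C)(C)C(C)(C)O1 | intermediate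
16 | 2-(trimethylsilyl)ethyl (2R,3S)-3-(2,2-diethoxyethyl)-2-[5-(2-methyl-1,3-dioxolan-2-yl)pent-1-en-2-yl]-5-oxopentanoate | C=C(CCCC1(C)OCCO1)[C@H](C(=O)OCC[Si](C)(C)C)[C@H](CC(OCC)OCC)CC=O | intermediate
17 | acetyl chloride | CC(=O)Cl | starting material
18 | 2-(trimethylsilyl)ethyl (2R,3R,4E)-3-(2,2-diethoxyethyl)-2-[5-(2-methyl-1,3-dioxolan-2-yl)pent-1-en-2-yl]-5-(morpholin-4-yl)pent-4-enoate | C=C(CCCC1(C)OCCO1)[C@H](C(=O)OCC[Si](C)(C)C)[C@H](CC(OCC)OCC)/C=C/N1CCOCC1 | intermediate
19 | 2-(trimethylsilyl)ethyl (2R,3S,4E)-4-acetyl-3-(2,2-diethoxyethyl)-2-[5-(2-methyl-1,3-dioxolan-2-yl)pent-1-en-2-yl]-5-(morpholin-4-yl)pent-4-enoate | C=C(CCCC1(C)OCCO1)[C@H](C(=O)OCC[Si](C)(C)C)[C@H](CC(OCC)OCC)/C(=C\N1CCOCC1)C(C)=O | intermediate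
20 | (2R,3S,4E)-4-acetyl-3-(2,2-diethoxyethyl)-2-[5-(2-methyl-1,3-dioxolan-2-yl)pent-1-en-2-yl]-5-(morpholin-4-yl)pent-4-enoic acid | C=C(CCCC1(C)OCCO1)[C@H](C(=O)O)[C@H](CC(OCC)OCC)/C(=C\N1CCOCC1)C(C)=O | intermediate
21 | methyl 2-hydroxy-2-methylpropanoate | COC(=O)C(C)(C)O | starting material
22 | methyl 2-methyl-2-(triethylsilyloxy)propanoate | COC(=O)C(C)(C)O[Si](CC)(CC)CC | intermediate
23 | 2-methyl-2-(triethylsilyloxy)propanal | O=CC(C)(C)O[Si](CC)(CC)CC | intermediate
24 | (2R,3S,4E)-4-[3-acetoxy-4-methyl-4-(triethylsilyloxy)pentanoyl]-3-(2,2-diethoxyethyl)-2-[5-(2-methyl-1,3-dioxolan-2-yl)pent-1-en-2-yl]-5-(morpholin-4-yl)pent-4-enoic acid (epimers at the acetoxy carbon) | C=C(CCCC1(C)OCCO1)[C@H](C(=O)O)[C@H](CC(OCC)OCC)/C(=C\N1CCOCC1)C(=O)CC(OC(C)=O)C(C)(C)O[Si](CC)(CC)CC | intermediate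
25 | (2R,3S)-3-[(1E)-1-(4-acetoxy-5,5-dimethyloxolan-2-ylidene)-2-oxoethyl]-5-oxo-2-(6-oxohept-1-en-2-yl)pentanoic acid (epimers at the acetoxy carbon) | C=C(CCCC(C)=O)[C@H](C(=O)O)[C@H](CC=O)/C(C=O)=C1/CC(OC(C)=O)C(C)(C)O1 | intermediate
26 | (2R,3S)-3-[(1E)-1-(5,5-dimethylfuran-2(5H)-ylidene)-2-oxoethyl]-5-oxo-2-(6-oxohept-1-en-2-yl)pentanoic acid (CNP0150297.1) | C=C(CCCC(C)=O)[C@H](C(=O)O)[C@H](CC=O)/C(C=O)=C1/C=CC(C)(C)O1 | target

**Step count and risks**

Total step count: 12. Longest linear sequence: 9 steps (1, 2, 4, 5, 6, 7, 8, 9, 12).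

The three steps most likely to fail:

1. Step 12 (Proposed new method). What may go wrong: incomplete capping of the aldolate, so that the secondary oxygen closes onto the formyl carbon (six-ring manifold); or loss of acetate before ring closure, which would give an (E)-enone that cannot cyclise. Fallback (known chemistry), setting out from 16 and coming back at 26: the enamine from 16 is acylated with (diethoxyphosphoryl)acetyl chloride and Et3N (Stork acylation) to the β-ketophosphonate vinylogous amide ester F1. Bu4NF frees the β-ketophosphonate acid F2. A Masamune–Roush Horner–Wadsworth–Emmons reaction (LiCl, DBU, MeCN) with 23 should give the (E)-enone acid F3, so that no aldol oxygen is ever present. Irradiation at 365 nm in 2 M HCl/THF should then isomerise the enone to its (Z)-form, whose tertiary hydroxyl (freed from silicon by the acid) closes onto the ketone in the known γ-hydroxy-enone cyclodehydration, while the acid releases the three carbonyl groups to give 26.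

2. Step 5. What may go wrong: loss of control over the enolate geometry of the cross-conjugated dienolate, leading to erosion of the C2/C3 diastereoselectivity, and base-mediated migration of the β,γ-alkene. Fallback, setting out from 5 and coming back at 16: 5 is converted with C6F5OH and EDC to the pentafluorophenyl ester F4. Cross-metathesis of 7 with allyl methyl carbonate gives the (E)-allyl carbonate F5. A synergistic allylic alkylation follows, with benzotetramisole as Lewis base for the C1-ammonium enolate of F4 and [Ir(cod)Cl]2 with a chiral phosphoramidite for the allyl fragment; the two catalysts control the two centres independently, and the antipode of each is chosen for 2R,3R. Addition of 2-(trimethylsilyl)ethanol and DMAP should then give the terminal alkene ester F6. F6 takes the place of 13 in step 7 (ethylene is lost instead of propene) and the route is rejoined at 16.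

3. Step 7. What may go wrong: slow turnover of the metathesis catalyst at the hindered, allylically branched internal alkene, with catalyst decay and self-metathesis of 14 taking over. Fallback, setting out from 13 and coming back at 16: 13 is cut with ethylene (second-generation Hoveyda–Grubbs catalyst, 1 atm) to the terminal alkene ester (the compound F6 above). This is hydroborated at the monosubstituted alkene with bis(3-methylbutan-2-yl)borane and oxidised (H2O2, NaHCO3) to the primary alcohol F7, and Dess–Martin periodinane then gives 16.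

**Further compounds**

F1 | step 12 | 2-(trimethylsilyl)ethyl (2R,3S,4E)-4-[2-(diethoxyphosphoryl)acetyl]-3-(2,2-diethoxyethyl)-2-[5-(2-methyl-1,3-dioxolan-2-yl)pent-1-en-2-yl]-5-(morpholin-4-yl)pent-4-enoate | C=C(CCCC1(C)OCCO1)[C@H](C(=O)OCC[Si](C)(C)C)[C@H](CC(OCC)OCC)/C(=C\N1CCOCC1)C(=O)CP(=O)(OCC)OCC
F2 | step 12 | (2R,3S,4E)-4-[2-(diethoxyphosphoryl)acetyl]-3-(2,2-diethoxyethyl)-2-[5-(2-methyl-1,3-dioxolan-2-yl)pent-1-en-2-yl]-5-(morpholin-4-yl)pent-4-enoic acid | C=C(CCCC1(C)OCCO1)[C@H](C(=O)O)[C@H](CC(OCC)OCC)/C(=C\N1CCOCC1)C(=O)CP(=O)(OCC)OCC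
F3 | step 12 | (2R,3S,4E)-3-(2,2-diethoxyethyl)-4-[(2E)-4-methyl-4-(triethylsilyloxy)pent-2-enoyl]-2-[5-(2-methyl-1,3-dioxolan-2-yl)pent-1-en-2-yl]-5-(morpholin-4-yl)pent-4-enoic acid | C=C(CCCC1(C)OCCO1)[C@H](C(=O)O)[C@H](CC(OCC)OCC)/C(=C\N1CCOCC1)C(=O)/C=C/C(C)(C)O[Si](CC)(CC)CC
F4 | step 5 | pentafluorophenyl 3-methylidene-6-(2-methyl-1,3-dioxolan-2-yl)hexanoate | C=C(CCCC1(C)OCCO1)CC(=O)Oc1c(F)c(F)c(F)c(F)c1F
F5 | step 5 | (2E)-5,5-diethoxypent-2-en-1-yl methyl carbonate | COC(=O)OC/C=C/CC(OCC)OCC
F6 | step 5 | 2-(trimethylsilyl)ethyl (2R,3R)-3-(2,2-diethoxyethyl)-2-[5-(2-methyl-1,3-dioxolan-2-yl)pent-1-en-2-yl]pent-4-enoate | C=C(CCCC1(C)OCCO1)[C@H](C(=O)OCC[Si](C)(C)C)[C@H](CC(OCC)OCC)C=C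
F7 | step 7 | 2-(trimethylsilyl)ethyl (2R,3S)-3-(2,2-diethoxyethyl)-5-hydroxy-2-[5-(2-methyl-1,3-dioxolan-2-yl)pent-1-en-2-yl]pentanoate | C=C(CCCC1(C)OCCO1)[C@H](C(=O)OCC[Si](C)(C)C)[C@H](CC(OCC)OCC)CCO
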